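**Plan**
1. Retrosynthesis: the C12–C13 bond is cut (B-alkyl Suzuki) into decalin 20 and butenolide enol triflate 30. The C4 quaternary centre is traced back to a temporary 18,6α-lactone ring on a C4 ketone. Ring B is then cut at C5–C6 and C8–C9 into the ring-A bis-nucleophile 5 and the masked 3-oxobutanal 7.
2. Enabling feature: ring B holds the 1,3-dioxygenated unit C6(OH)–C7–C8(OH)(CH3) between C5 and C9, which both sit on the quaternary C10. With a carbonyl at C4, O=C4–C5–C6–OH is an aldol and HO–C8–C9–C11=C12 is a homoallylic alcohol, so a C5 enolate and an (E)-allylboronate ending at C9 can be annulated with one aldehyde–ketone.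
3. Forward order: ring A with C10 (asymmetric conjugate addition); ring B in one pot (boron aldol, then intramolecular allylboration); temporary lactone C18–O6 (carbonylation, reductive methylation) and its reduction; chain by Suzuki coupling; global deprotection.
4. Stereochemistry: C10 from the chiral copper catalyst; C5, C6, C8, C9 relayed from C10 through two chair transition states; C4 from the lactone tether to 6α-O; C14/C15 from L-tartaric acid; C16 from a catalyst-controlled alkynylation.

Key step: step 4

Remark: labdane-type numbering is used. Ring A = C1–C5 and C10; ring B = C5–C10; C17 = methyl on C8; C18 = oxygenated carbon on C4 (α); C19 = methyl on C4 (β); C20 = methyl on C10; chain C11–C12–C13(=CH2)–C14–C15–C16, with C16 the butenolide ring carbon; α = face opposite to C20.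

Step 1
Reactants: 1 3-methylcyclohex-2-en-1-one
Product: 3 (R)-trimethyl[(3-methyl-3-vinylcyclohex-1-en-1-yl)oxy]silane, via dimethylaluminium enolate 2 (not isolated)
Conditions: CH2=CHMgBr, Me2AlCl, Et2O, −30 °C; 1, Cu(MeCN)4BF4 (5 mol %), chiral phosphinamine ligand Ph2P–N[CH(Me)Ph]2 (the enantiomer that gives the 3R adduct, 6 mol %), −30 °C; then Me3SiOTf, −30 to 0 °C
Reagents that add atoms: vinylmagnesium bromide, C=C[Mg]Br; trimethylsilyl trifluoromethanesulfonate, C[Si](C)(C)OS(=O)(=O)C(F)(F)F
Why: Copper-catalysed asymmetric conjugate addition of an alkenylalane to a β-substituted cyclic enone should create the C10 quaternary centre under ligand control, and O-silylation of the aluminium enolate fixes the enol double bond regiospecifically at C4=C5.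

Step 2
Reactants: 3 (R)-trimethyl[(3-methyl-3-vinylcyclohex-1-en-1-yl)oxy]silane; 4 allylboronic acid pinacol ester
Product: 5 trimethyl({(3R)-3-methyl-3-[(1E)-3-(4,4,5,5-tetramethyl-1,3,2-dioxaborolan-2-yl)prop-1-en-1-yl]cyclohex-1-en-1-yl}oxy)silane
Conditions: second-generation Hoveyda–Grubbs catalyst (5 mol %), 4 (3 equiv), CH2Cl2, 40 °C
Reagents that add atoms: none
Why: Olefin cross-metathesis between the vinyl group on the quaternary carbon (which cannot homodimerise) and the unhindered allylboronate should give the linear (E)-allylboronate, the trisubstituted enol ether being too hindered to enter the catalytic cycle.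

Step 3
Reactants: 6 ethyl 2-(2-methyl-1,3-dioxolan-2-yl)acetate
Product: 7 2-(2-methyl-1,3-dioxolan-2-yl)acetaldehyde
Conditions: i-Bu2AlH, CH2Cl2, −78 °C
Reagents that add atoms: none
Why: Partial reduction of an ester by i-Bu2AlH at low temperature stops at the aldehyde because the tetrahedral aluminium hemiacetal survives until work-up.

Step 4
Reactants: 5 silyl enol ether allylboronate; 7 2-(2-methyl-1,3-dioxolan-2-yl)acetaldehyde
Product: 12 trans-decalone (C4 ketone; 5α-H; 6α-OH; 8α-OH; 8β-CH3; 9β-vinyl; 10β-CH3), via dibutylboron enolate 8 (not isolated), via boron aldolate 9 (not isolated), via hydroxy diketone 10 (not isolated), via pinacol borate 11 (not isolated)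
Conditions: 5, Bu2BOTf, CH2Cl2, −78 to 0 °C; 7 (0.95 equiv), −78 °C; then 1 M HCl, THF, 0 to 40 °C; NaHCO3 work-up
Reagents that add atoms: water, O
Why: Exchange of silicon for boron turns 5 into the regiodefined boron enolate 8, which adds to aldehyde 7 through a Zimmerman–Traxler chair to form C5–C6 (9); aqueous acid then cleaves the borinate and the dioxolane, and the freed C8 methyl ketone of 10 is attacked by C9, the γ-carbon of the (E)-allylboronate, through a second six-membered chair that forms C8–C9 and leaves the C11=C12 vinyl group (11, hydrolysed to 12). The closest known reaction types are the anti-selective boron aldol of cyclohexanone enolates and the intramolecular allylboration of carbonyl groups that gives trans-2-vinylcycloalkanols, run here one after the other as an annulation of a 1,3-bis-nucleophile with a 1,3-dielectrophile. Ring B is the only ring closed, as a six-membered carbocycle by 6-exo-trig addition of the allyl terminus C9 to the C8 carbonyl, in a chair that is trans-fused both to ring A and to the boron-containing chair. C5 is set by approach of the aldehyde anti to the 3-borylpropenyl group on the adjacent quaternary C10, C6 by the fixed (E)-enolate geometry of the ring (anti aldol, which becomes the equatorial 6α-OH), and C8 and C9 together by the (E)-allylboronate geometry in the all-chair array, which places 8-OH and 9-vinyl trans-diequatorial and the 8-methyl axial. The step needs chemo- and regioselectivity (C5 to the aldehyde carbon, C9 to the ketone carbon), which is secured by the dioxolane mask on C8 and by the inertness of the pinacol allylboronate towards aldehydes at −78 °C, so that the ketone appears only after the aldol is complete. Facial selectivity at C5 rests on the size difference between methyl and the alkenyl group and is the least secure element.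

Step 5
Reactants: 12 trans-decalone diol
Product: 13 6,8-bis(trimethylsilyl) ether of 12
Conditions: N-(trimethylsilyl)imidazole, CH2Cl2, 23 °C
Reagents that add atoms: N-(trimethylsilyl)imidazole, C[Si](C)(C)n1ccnc1
Why: Neutral silylation caps the secondary and the tertiary hydroxyl without enolising the ketone, so that the β-oxygen cannot trigger a retro-aldol cleavage in the basic step that follows.

Step 6
Reactants: 13 bis(trimethylsilyl) ether
Product: 15 C3=C4 enol triflate with free 6α- and 8α-hydroxyls, via bis-silylated enol triflate 14 (not isolated)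
Conditions: KN(SiMe3)2, PhNTf2, THF, −78 to 0 °C; then pyridinium p-toluenesulfonate, MeOH, 23 °C
Reagents that add atoms: N-phenylbis(trifluoromethanesulfonimide), O=S(=O)(N(c1ccccc1)S(=O)(=O)C(F)(F)F)C(F)(F)F
Why: Kinetic deprotonation by the bulky amide occurs at the unhindered C3 methylene and O-triflation of the enolate gives the C3=C4 enol triflate, after which mild acidic methanolysis removes both trimethylsilyl ethers.

Step 7
Reactants: 15 enol triflate diol
Product: 16 unsaturated 18,6α-lactone (C18(=O) on C4, C3=C4, lactone oxygen on C6; 8α-OH; 9β-vinyl)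
Conditions: Pd(PPh3)4 (5 mol %), CO (1 atm), Et3N, MeCN, 60 °C
Reagents that add atoms: carbon monoxide, [C-]#[O+]
Why: Palladium-catalysed carbonylation of the enol triflate gives an acylpalladium species at C18 that is trapped by the peri 6α-hydroxyl in a five-membered ring (intramolecular alkoxycarbonylation), the tertiary 8-hydroxyl being too remote and too hindered to compete.

Step 8
Reactants: 16 unsaturated lactone
Product: 18 4β-methyl-18,6α-lactone (8α-OH; 9β-vinyl), via lithium lactone enolate 17 (not isolated)
Conditions: LiBH(s-Bu)3, THF, −78 °C; then MeI, N,N'-dimethylpropyleneurea, −78 to 0 °C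
Reagents that add atoms: iodomethane, CI
Why: Conjugate hydride addition to the α-alkylidene lactone gives the lactone enolate, and its methylation can only occur on the β face because C18 is held on the α side by the lactone bridge to 6α-O, which sets the C4 quaternary centre (4β-methyl, 4α-C18).

Step 9
Reactants: 18 methylated lactone
Product: 19 6α,8α,18-triol (9β-vinyl)
Conditions: LiAlH4, THF, 0 to 23 °C
Reagents that add atoms: none
Why: Hydride reduction of the γ-lactone opens the temporary ring to the 6α,18-diol without touching the vinyl group or any stereocentre.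

Step 10
Reactants: 19 triol
Product: 20 6,8,18-tris(triethylsilyl) ether of 19
Conditions: Et3SiOTf, 2,6-lutidine, CH2Cl2, −78 to 0 °C
Reagents that add atoms: triethylsilyl trifluoromethanesulfonate, CC[Si](CC)(CC)OS(=O)(=O)C(F)(F)F
Why: The silyl triflate is reactive enough to silylate the primary, the secondary and the hindered tertiary hydroxyl, which keeps them from consuming the borane in the coupling step.

Step 11
Reactants: 21 dimethyl (4R,5R)-2,2-dimethyl-1,3-dioxolane-4,5-dicarboxylate
Product: 22 (4R,5R)-N4,N5-dimethoxy-N4,N5,2,2-tetramethyl-1,3-dioxolane-4,5-dicarboxamide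
Conditions: MeNH(OMe)·HCl, i-PrMgCl, THF, −20 to 0 °C
Reagents that add atoms: N,O-dimethylhydroxylamine hydrochloride, CNOC.Cl
Why: Aminolysis of both esters by the chloromagnesium amide gives the bis(Weinreb amide) without epimerisation of the trans-dioxolane.

Step 12
Reactants: 22 bis(Weinreb amide)
Product: 23 (4R,5R)-5-acetyl-N-methoxy-N,2,2-trimethyl-1,3-dioxolane-4-carboxamide
Conditions: MeMgBr (1.1 equiv), THF, −20 to 0 °C
Reagents that add atoms: methylmagnesium bromide, C[Mg]Br
Why: The chelated tetrahedral intermediate of a Weinreb amide prevents over-addition, and because the two amides of the C2-symmetric substrate are equivalent, one equivalent of Grignard reagent should give a single mono-ketone.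

Step 13
Reactants: 23 keto amide
Product: 24 1-{(4R,5R)-5-[methoxy(methyl)carbamoyl]-2,2-dimethyl-1,3-dioxolan-4-yl}vinyl trifluoromethanesulfonate
Conditions: KN(SiMe3)2, PhNTf2, THF, −78 °C
Reagents that add atoms: N-phenylbis(trifluoromethanesulfonimide), O=S(=O)(N(c1ccccc1)S(=O)(=O)C(F)(F)F)C(F)(F)F
Why: Kinetic enolisation of the methyl ketone occurs at the methyl group and not at the ring methine (whose enolate would be exocyclic to the dioxolane), and O-triflation gives the 1,1-disubstituted enol triflate that later becomes C13=CH2.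

Step 14
Reactants: 24 enol triflate Weinreb amide
Product: 25 1-[(4R,5R)-5-formyl-2,2-dimethyl-1,3-dioxolan-4-yl]vinyl trifluoromethanesulfonate
Conditions: i-Bu2AlH, THF, −78 °C
Reagents that add atoms: none
Why: Reduction of a Weinreb amide by i-Bu2AlH stops at the chelated hemiaminal and gives the α-alkoxy aldehyde on work-up, the enol triflate being inert at this temperature.

Step 15
Reactants: 25 aldehyde; 26 methyl propiolate
Product: 28 propargylic alcohol (methyl 4-hydroxybut-2-ynoate carrying the trans-dioxolane at C4; new carbinol 15,16-syn), via methylzinc alkynylide 27 (not isolated)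
Conditions: Me2Zn, ProPhenol ligand (20 mol %, the enantiomer that gives the 15,16-syn carbinol), Ph3P=O (40 mol %), toluene, 4 °C
Reagents that add atoms: none
Why: Zinc–ProPhenol-catalysed addition of the zinc alkynylide of methyl propiolate to the aldehyde (asymmetric alkynylation) sets C16 under catalyst control, in the sense that chelation of zinc between the aldehyde and the α-oxygen also favours.

Step 16
Reactants: 28 propargylic alcohol
Product: 30 butenolide enol triflate (5-substituted 4-methylfuran-2(5H)-one carrying the trans-dioxolane and the 1-(triflyloxy)vinyl group), via hydroxy enoate 29 (not isolated)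
Conditions: Me2CuLi (from MeLi and CuI), THF, −78 °C; NH4Cl work-up, then 23 °C
Reagents that add atoms: lithium dimethylcuprate, [Li+].C[Cu-]C
Why: syn-Carbocupration of the ynoate puts the methyl group on the β-carbon and leaves the carbinol carbon cis to the ester, so the (Z)-enoate lactonises to the 4-methylbutenolide, while the enol triflate should not couple with the cuprate at −78 °C.

Step 17
Reactants: 20 tris(triethylsilyl) ether; 30 butenolide enol triflate
Product: 32 protected coupling product (tris-silyl ether; 14,15-acetonide), via B-alkylborane 31 (not isolated)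
Conditions: 9-BBN, THF, 23 °C; then 30, Pd(dppf)Cl2 (5 mol %), AsPh3, Cs2CO3, DMF–H2O, 23 °C
Reagents that add atoms: none
Why: Anti-Markovnikov hydroboration of the terminal vinyl group and B-alkyl Suzuki–Miyaura coupling of the primary alkylborane with the enol triflate join C12 to C13 and deliver the 1,1-disubstituted alkene directly.

Step 18
Reactants: 32 protected coupling product
Product: 33 CNP0301623.1
Conditions: CF3CO2H–H2O–THF (1:1:4), 0 to 23 °C
Reagents that add atoms: none
Why: Aqueous acid hydrolyses the three triethylsilyl ethers and the isopropylidene acetal in one operation, under conditions the butenolide, the exocyclic alkene and the tertiary alcohol should survive.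

**Compound list**
1 | 3-methylcyclohex-2-en-1-one | CC1=CC(=O)CCC1 | starting material
2 | dimethylaluminium (R)-3-methyl-3-vinylcyclohex-1-en-1-olate | C=C[C@@]1(C)CCCC(O[Al](C)C)=C1 | intermediate
3 | (R)-trimethyl[(3-methyl-3-vinylcyclohex-1-en-1-yl)oxy]silane | C=C[C@@]1(C)CCCC(O[Si](C)(C)C)=C1 | intermediate
4 | allylboronic acid pinacol ester (2-allyl-4,4,5,5-tetramethyl-1,3,2-dioxaborolane) | C=CCB1OC(C)(C)C(C)(C)O1 | starting material
5 | trimethyl({(3R)-3-methyl-3-[(1E)-3-(4,4,5,5-tetramethyl-1,3,2-dioxaborolan-2-yl)prop-1-en-1-yl]cyclohex-1-en-1-yl}oxy)silane | CC1(C)OB(C/C=C/[C@@]2(C)CCCC(O[Si](C)(C)C)=C2)OC1(C)C | intermediate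
6 | ethyl 2-(2-methyl-1,3-dioxolan-2-yl)acetate | CCOC(=O)CC1(C)OCCO1 | starting material
7 | 2-(2-methyl-1,3-dioxolan-2-yl)acetaldehyde | O=CCC1(C)OCCO1 | intermediate
8 | dibutylboron enolate of 5 (Bu2B–O on C4, C4=C5) | CC1(C)OB(C/C=C/[C@@]2(C)CCCC(OB(CCCC)CCCC)=C2)OC1(C)C | intermediate
9 | dibutylboron aldolate (C4 ketone; C5 chain cis to C20 and trans to the alkenyl group; 6-O–BBu2, anti aldol; C8 as dioxolane) | CC1(C)OB(C/C=C/[C@@]2(C)CCCC(=O)[C@@H]2[C@@H](OB(CCCC)CCCC)CC2(C)OCCO2)OC1(C)C | intermediate
10 | hydroxy diketone (C4 ketone; 5α-H; 6-OH anti; C8 methyl ketone; (E)-C9=C11–C12H2–B(pinacolato)) | CC1(C)OB(C/C=C/[C@@]2(C)CCCC(=O)[C@@H]2[C@@H](O)CC(C)=O)OC1(C)C | intermediate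
11 | 8-O-pinacol borate of 12 | C=C[C@@H]1[C@@]2(C)CCCC(=O)[C@@H]2[C@@H](O)C[C@@]1(C)OB1OC(C)(C)C(C)(C)O1 | intermediate
12 | trans-decalone: C4 ketone, 5α-H, 6α-OH, 8α-OH, 8β-CH3, 9β-vinyl, 10β-CH3 | C=C[C@@H]1[C@@]2(C)CCCC(=O)[C@@H]2[C@@H](O)C[C@@]1(C)O | intermediate
13 | 6,8-bis(trimethylsilyl) ether of 12 | C=C[C@@H]1[C@@]2(C)CCCC(=O)[C@@H]2[C@@H](O[Si](C)(C)C)C[C@@]1(C)O[Si](C)(C)C | intermediate
14 | 6,8-bis(trimethylsilyl) ether of enol triflate 15 | C=C[C@@H]1[C@@]2(C)CCC=C(OS(=O)(=O)C(F)(F)F)[C@@H]2[C@@H](O[Si](C)(C)C)C[C@@]1(C)O[Si](C)(C)C | intermediate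
15 | C3=C4 enol triflate (4-OTf) with 6α-OH, 8α-OH, 9β-vinyl | C=C[C@@H]1[C@@]2(C)CCC=C(OS(=O)(=O)C(F)(F)F)[C@@H]2[C@@H](O)C[C@@]1(C)O | intermediate
16 | unsaturated 18,6α-lactone (C3=C4; C18(=O) on C4; lactone O on C6; 8α-OH; 9β-vinyl) | C=C[C@@H]1[C@@]2(C)CCC=C3[C@@H]2[C@@H](OC3=O)C[C@@]1(C)O | intermediate
17 | lithium enolate of the saturated 18,6α-lactone (C4=C18–OLi) | [Li+].C=C[C@@H]1[C@@]2(C)CCCC3[C@@H]2[C@@H](OC=3[O-])C[C@@]1(C)O | intermediate
18 | 4β-methyl-18,6α-lactone (8α-OH; 9β-vinyl) | C=C[C@@H]1[C@@]2(C)CCC[C@@](C)(C3=O)[C@@H]2[C@@H](O3)C[C@@]1(C)O | intermediate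
19 | 6α,8α,18-triol (4β,8β,10β-trimethyl; 9β-vinyl; 5α-H) | C=C[C@@H]1[C@@]2(C)CCC[C@@](C)(CO)[C@@H]2[C@@H](O)C[C@@]1(C)O | intermediate
20 | 6,8,18-tris(triethylsilyl) ether of 19 | C=C[C@@H]1[C@@]2(C)CCC[C@@](C)(CO[Si](CC)(CC)CC)[C@@H]2[C@@H](O[Si](CC)(CC)CC)C[C@@]1(C)O[Si](CC)(CC)CC | intermediate
21 | dimethyl (4R,5R)-2,2-dimethyl-1,3-dioxolane-4,5-dicarboxylate (from L-tartaric acid) | COC(=O)[C@@H]1OC(C)(C)O[C@H]1C(=O)OC | starting material
22 | (4R,5R)-N4,N5-dimethoxy-N4,N5,2,2-tetramethyl-1,3-dioxolane-4,5-dicarboxamide | CON(C)C(=O)[C@@H]1OC(C)(C)O[C@H]1C(=O)N(C)OC | intermediate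
23 | (4R,5R)-5-acetyl-N-methoxy-N,2,2-trimethyl-1,3-dioxolane-4-carboxamide | CC(=O)[C@@H]1OC(C)(C)O[C@H]1C(=O)N(C)OC | intermediate
24 | 1-{(4R,5R)-5-[methoxy(methyl)carbamoyl]-2,2-dimethyl-1,3-dioxolan-4-yl}vinyl trifluoromethanesulfonate | C=C(OS(=O)(=O)C(F)(F)F)[C@@H]1OC(C)(C)O[C@H]1C(=O)N(C)OC | intermediate
25 | 1-[(4R,5R)-5-formyl-2,2-dimethyl-1,3-dioxolan-4-yl]vinyl trifluoromethanesulfonate | C=C(OS(=O)(=O)C(F)(F)F)[C@@H]1OC(C)(C)O[C@H]1C=O | intermediate
26 | methyl propiolate | C#CC(=O)OC | starting material
27 | methyl 3-(methylzincio)propiolate | C[Zn]C#CC(=O)OC | intermediate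
28 | propargylic alcohol: methyl 4-hydroxybut-2-ynoate with the trans-dioxolane (bearing the 1-(triflyloxy)vinyl group) on C4, 15,16-syn | C=C(OS(=O)(=O)C(F)(F)F)[C@@H]1OC(C)(C)O[C@H]1[C@H](O)C#CC(=O)OC | intermediate
29 | (Z)-γ-hydroxy-β-methyl enoate from 28 | C=C(OS(=O)(=O)C(F)(F)F)[C@@H]1OC(C)(C)O[C@H]1[C@H](O)/C(C)=C\C(=O)OC | intermediate
30 | butenolide enol triflate: 4-methylfuran-2(5H)-one with the trans-dioxolane (bearing the 1-(triflyloxy)vinyl group) on C5 | C=C(OS(=O)(=O)C(F)(F)F)[C@@H]1OC(C)(C)O[C@H]1[C@@H]1OC(=O)C=C1C | intermediate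
31 | B-alkyl-9-borabicyclo[3.3.1]nonane from 20 (boron on C12) | B1(CC[C@@H]2[C@@]3(C)CCC[C@@](C)(CO[Si](CC)(CC)CC)[C@@H]3[C@@H](O[Si](CC)(CC)CC)C[C@@]2(C)O[Si](CC)(CC)CC)C2CCCC1CCC2 | intermediate
32 | protected target: 6,8,18-tris(triethylsilyl) ether, 14,15-O-isopropylidene | C=C(CC[C@@H]1[C@@]2(C)CCC[C@@](C)(CO[Si](CC)(CC)CC)[C@@H]2[C@@H](O[Si](CC)(CC)CC)C[C@@]1(C)O[Si](CC)(CC)CC)[C@@H]1OC(C)(C)O[C@H]1[C@@H]1OC(=O)C=C1C | intermediate
33 | CNP0301623.1 (6α,8α,18-trihydroxy decalin; 9β-chain CH2CH2–C(=CH2)–CH(OH)–CH(OH)–butenolide; 14S,15R,16R) | C=C(CC[C@@H]1[C@@]2(C)CCC[C@@](C)(CO)[C@@H]2[C@@H](O)C[C@@]1(C)O)[C@H](O)[C@@H](O)[C@@H]1OC(=O)C=C1C | target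

**Summary**
Total steps: 18. Longest linear sequence: 11 steps (steps 1, 2, 4–10, 17, 18).

**Steps most likely to fail**

Step 4. The faces of the enolate carbon C5 may be discriminated too weakly by the quaternary C10 (methyl versus alkenyl), which would divert material into the diastereomeric ring-B series. Ring closure may also be slow against the developing 1,3-diaxial methyl/methyl contact, so that dehydration of the aldol competes. The fallback sets out from 5 and comes back at 12; it moves stereocontrol from the substrate to a chiral catalyst and runs the annulation stepwise. Enol silane 5 is converted with SiCl4 and catalytic Hg(OAc)2 into the trichlorosilyl enol ether F1. Chiral-phosphoramide-catalysed aldol addition of F1 to 7 (closed, anti-selective transition state at hexacoordinate silicon, enolate face chosen by the catalyst) gives, after NaHCO3 work-up, the isolated anti aldol with intact dioxolane and allylboronate F2, from which any minor diastereomer can be removed. F2 is then treated with aqueous HCl in THF, if necessary with catalytic Sc(OTf)3 to accelerate the allylboration, to unmask the ketone and close ring B to 12.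

Step 2. Productive metathesis at the vinyl group next to the quaternary carbon may be slow, and the trimethylsilyl enol ether may be hydrolysed during the long reaction. The fallback sets out from 3 and comes back at 12; it runs the aldol before the metathesis so that the labile enol ether is used first. Compound 3 is converted into its dibutylboron enolate (Bu2BOTf) and added to 7 to give the isolated vinyl aldol F3. Cross-metathesis of the robust ketone F3 with 4 (second-generation Hoveyda–Grubbs catalyst) gives the allylboronate aldol F4. Aqueous acid then unmasks the ketone and closes ring B to 12.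

Step 17. The base-sensitive butenolide may epimerise at C16 or open under the aqueous carbonate of the coupling, and transmetalation of the hindered alkylborane may be slow. The fallback sets out from 20 and 24 and comes back at 32; it couples before the butenolide exists. Borane 31 (from 20 and 9-BBN) is coupled under the same palladium conditions with the base-stable enol triflate 24 to give the coupled Weinreb amide F5. i-Bu2AlH reduces F5 to the coupled aldehyde F6. Zinc–ProPhenol alkynylation of F6 with 26 gives the coupled propargylic alcohol F7. Me2CuLi then adds to the ynoate and the (Z)-enoate lactonises to 32.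

**Further compounds**
F1 | step 4 | trichlorosilyl enol ether corresponding to 5 | CC1(C)OB(C/C=C/[C@@]2(C)CCCC(O[Si](Cl)(Cl)Cl)=C2)OC1(C)C
F2 | step 4 | anti aldol with intact dioxolane and allylboronate (free 6-OH) | CC1(C)OB(C/C=C/[C@@]2(C)CCCC(=O)[C@@H]2[C@@H](O)CC2(C)OCCO2)OC1(C)C
F3 | step 2 | vinyl aldol (C4 ketone, 6-OH anti, C8 as dioxolane, vinyl on C10) | C=C[C@@]1(C)CCCC(=O)[C@@H]1[C@@H](O)CC1(C)OCCO1
F4 | step 2 | allylboronate aldol with intact dioxolane (same structure as F2) | CC1(C)OB(C/C=C/[C@@]2(C)CCCC(=O)[C@@H]2[C@@H](O)CC2(C)OCCO2)OC1(C)C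
F5 | step 17 | coupled Weinreb amide (tris-silyl decalin joined at C12–C13 to the dioxolane amide) | C=C(CC[C@@H]1[C@@]2(C)CCC[C@@](C)(CO[Si](CC)(CC)CC)[C@@H]2[C@@H](O[Si](CC)(CC)CC)C[C@@]1(C)O[Si](CC)(CC)CC)[C@@H]1OC(C)(C)O[C@H]1C(=O)N(C)OC
F6 | step 17 | coupled aldehyde | C=C(CC[C@@H]1[C@@]2(C)CCC[C@@](C)(CO[Si](CC)(CC)CC)[C@@H]2[C@@H](O[Si](CC)(CC)CC)C[C@@]1(C)O[Si](CC)(CC)CC)[C@@H]1OC(C)(C)O[C@H]1C=O
F7 | step 17 | coupled propargylic alcohol (15,16-syn) | C=C(CC[C@@H]1[C@@]2(C)CCC[C@@](C)(CO[Si](CC)(CC)CC)[C@@H]2[C@@H](O[Si](CC)(CC)CC)C[C@@]1(C)O[Si](CC)(CC)CC)[C@@H]1OC(C)(C)O[C@H]1[C@H](O)C#CC(=O)OC
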